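**Retrosynthetic overview**
1. Spiro-cyclohexene: Diels–Alder disconnection (C-2–C-4' and C-14–C-15') into an (11S) guaianolide trienone (diene) and an (11R) α-methylene-cyclopentanone guaianolide (dienophile); a suprafacial 1,3-H shift then sets C-10.
2. Each seven-membered ring: C-1–C-10 bond by 7-exo Heck (diene half) or reductive Heck (dienophile half) closure of a vinyl bromide onto a 5-methylidenecyclopent-2-enone.
3. The two C-11 epimers: one conjugate addition to the butenolide (C-7–C-8), protonated kinetically (11R) or equilibrated (11S).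
4. C-5–C-6 bond and first stereocentres: organocatalytic asymmetric allylic alkylation of an achiral cyclopentenone Morita–Baylis–Hillman carbonate with 3-methylfuran-2(5H)-one.
5. Ring order: cyclopentanone and butenolide rings are bought and joined first, then each cycloheptane, last the spiro-cyclohexene.

Assumption: the target is taken exactly as drawn (guaiane numbering, primes for the spiro half: 5R,6S,7S,10S,11S,1'R,4'R,5'R,6'S,7'S,11'R); 2-(hydroxymethyl)cyclopent-2-en-1-one, 3-methylfuran-2(5H)-one and 3-bromobut-3-en-1-ol are bought.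

**Step 1**
Reactants: 1 2-(hydroxymethyl)cyclopent-2-en-1-one
Product: 2 tert-butyl (5-oxocyclopent-1-en-1-yl)methyl carbonate
Conditions: Boc2O (1.2 equiv), DMAP (5 mol%), CH2Cl2, 0 °C to rt
Reagents that add atoms: di-tert-butyl dicarbonate, CC(C)(C)OC(=O)OC(=O)OC(C)(C)C
Why: DMAP-catalysed O-acylation of the primary allylic alcohol installs a leaving group that later releases CO2 and tert-butoxide as the in situ base; no stereocentre is formed.

**Step 2**
Reactants: 2 tert-butyl (5-oxocyclopent-1-en-1-yl)methyl carbonate; 3 3-methylfuran-2(5H)-one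
Product: 4 (5S)-3-methyl-5-[(1R)-2-methylidene-3-oxocyclopentyl]furan-2(5H)-one
Conditions: 3 (3 equiv), (DHQD)2PYR or (DHQ)2PYR (10 mol%, the pseudoenantiomer giving 4), PhCF3, 4 Å MS, 0 °C
Reagents that add atoms: none
Why: Proposed new method: the cinchona tertiary amine displaces tert-butyl carbonate from 2 and, after allylic transposition, rests as the chiral 2-(ammoniomethyl)cyclopent-2-enone cation ion-paired with the 2-oxidofuran formed from 3 by the released tert-butoxide, and γ-attack of this dienolate on the ring β-carbon with SN2' loss of the amine regenerates the exocyclic methylene and sets C-5 (R) and C-6 (S) within the ion pair; the closest known reaction type is the cinchona-amine-catalysed asymmetric allylic alkylation of acyclic Morita–Baylis–Hillman carbonates with butenolides, here extended to a formaldehyde-derived cyclic-enone carbonate whose new stereocentre is a ring carbon.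

**Step 3**
Reactants: 4 (5S)-3-methyl-5-[(1R)-2-methylidene-3-oxocyclopentyl]furan-2(5H)-one
Product: 5 (5S)-5-[(1R,3S)-3-hydroxy-2-methylidenecyclopentyl]-3-methylfuran-2(5H)-one
Conditions: NaBH4, CeCl3·7H2O, MeOH, −78 °C
Reagents that add atoms: none
Why: Luche reduction (1,2-selective) masks the α-methylene ketone as an allylic alcohol so that the butenolide is the only Michael acceptor left; hydride enters anti to the C-5 substituent (3S major), a centre that is erased in steps 7 and 9.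

**Step 4**
Reactants: 6 3-bromobut-3-en-1-ol
Product: 7 2,4-dibromobut-1-ene
Conditions: CBr4, PPh3, CH2Cl2, 0 °C
Reagents that add atoms: carbon tetrabromide, BrC(Br)(Br)Br
Why: Appel bromination of the primary alcohol; the vinyl bromide is inert.

**Step 5**
Reactants: 5 (5S)-5-[(1R,3S)-3-hydroxy-2-methylidenecyclopentyl]-3-methylfuran-2(5H)-one; 7 2,4-dibromobut-1-ene
Product: 10 (3R,4S,5S)-4-(3-bromobut-3-en-1-yl)-5-[(1R,3S)-3-hydroxy-2-methylidenecyclopentyl]-3-methyloxolan-2-one, via Grignard reagent 8 (not isolated), via bis-silyl ketene acetal 9 (not isolated)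
Conditions: 7, Mg, THF, 0 °C (gives 8, 2.5 equiv); then 5, CuBr·SMe2 (20 mol%), TMSCl (3 equiv), THF, −78 to −40 °C; then AcOH, THF/H2O, −40 to 0 °C
Reagents that add atoms: none
Why: Copper-catalysed conjugate addition of 8 occurs anti to the C-6 substituent of the butenolide (sets C-7 as S, 6,7-trans), TMSCl traps the enolate (and the alkoxide) as 9, and kinetic protonation of 9 anti to the new C-7 chain gives the 7,11-cis lactone (11R).

**Step 6**
Reactants: 10 (3R,4S,5S)-4-(3-bromobut-3-en-1-yl)-5-[(1R,3S)-3-hydroxy-2-methylidenecyclopentyl]-3-methyloxolan-2-one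
Product: 11 (3S,4S,5S)-4-(3-bromobut-3-en-1-yl)-5-[(1R,3S)-3-hydroxy-2-methylidenecyclopentyl]-3-methyloxolan-2-one
Conditions: KOt-Bu (20 mol%), t-BuOH/THF, 0 °C to rt
Reagents that add atoms: none
Why: Base-mediated epimerisation through the lactone enolate gives the thermodynamically preferred all-trans lactone (11S); no other centre is acidic at this stage.

**Step 7**
Reactants: 10 (3R,4S,5S)-4-(3-bromobut-3-en-1-yl)-5-[(1R,3S)-3-hydroxy-2-methylidenecyclopentyl]-3-methyloxolan-2-one
Product: 13 (3R,4S,5S)-4-(3-bromobut-3-en-1-yl)-3-methyl-5-[(1R)-5-methylidene-4-oxocyclopent-2-en-1-yl]oxolan-2-one, via enone 12 (not isolated)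
Conditions: IBX (3 equiv), DMSO, 25 then 75 °C
Reagents that add atoms: none
Why: IBX oxidises the allylic alcohol to 12 and then dehydrogenates its only enolisable α-position (C-2, because C-4 carries the methylidene) in a Nicolaou-type IBX dehydrogenation, giving the cross-conjugated dienone; the carbinol centre disappears.

**Step 8**
Reactants: 13 (3R,4S,5S)-4-(3-bromobut-3-en-1-yl)-3-methyl-5-[(1R)-5-methylidene-4-oxocyclopent-2-en-1-yl]oxolan-2-one
Product: 14 (3R,3aS,6aR,9aR,9bS)-3-methyl-6,9-dimethylidene-octahydroazuleno[4,5-b]furan-2,8-dione, that is (11R)-3-oxoguaia-4(15),10(14)-dien-12,6α-olide (1α-H, 5α-H, 6β-H, 7α-H, 11α-H)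
Conditions: Pd(OAc)2 (10 mol%), HCO2Na (1.5 equiv), n-Bu4NCl (1 equiv), DMF, 60 °C
Reagents that add atoms: none
Why: Intramolecular reductive Heck reaction: 7-exo carbopalladation of the ring enone at its β-carbon C-1, delivered from the face of the C-5 tether, gives the cis-fused hydroazulenone (1R) and formate reduces the palladium enolate.

**Step 9**
Reactants: 11 (3S,4S,5S)-4-(3-bromobut-3-en-1-yl)-5-[(1R,3S)-3-hydroxy-2-methylidenecyclopentyl]-3-methyloxolan-2-one
Product: 16 (3S,4S,5S)-4-(3-bromobut-3-en-1-yl)-3-methyl-5-[(1R)-5-methylidene-4-oxocyclopent-2-en-1-yl]oxolan-2-one, via enone 15 (not isolated)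
Conditions: IBX (3 equiv), DMSO, 25 then 75 °C
Reagents that add atoms: none
Why: Same IBX alcohol oxidation and regiodefined dehydrogenation as in step 7, here in the 11S series.

**Step 10**
Reactants: 16 (3S,4S,5S)-4-(3-bromobut-3-en-1-yl)-3-methyl-5-[(1R)-5-methylidene-4-oxocyclopent-2-en-1-yl]oxolan-2-one; 14 (11R)-3-oxoguaia-4(15),10(14)-dien-12,6α-olide
Product: 19 CNP0240988.1, via trienone 17 (not isolated), via Diels–Alder adduct 18 (not isolated)
Conditions: 14 (3 equiv, excess recovered), Pd(OAc)2 (10 mol%), n-Bu4NCl, NaHCO3, PhMe/DMF, 60 °C; then TBD (20 mol%), 25 °C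
Reagents that add atoms: none
Why: Intramolecular Heck reaction (7-exo, then β-hydride elimination) gives the s-cis-locked trienone 17, which undergoes Diels–Alder reaction with 14 with ortho regiochemistry on the α-face of both partners (sets spiro C-4' as R, H-2 β), and a TBD-mediated suprafacial 1,3-prototropic shift carries H-2 to C-10 (10S) while moving the alkene into conjugation.

**Compound list**
1 | 2-(hydroxymethyl)cyclopent-2-en-1-one | O=C1CCC=C1CO | starting material
2 | tert-butyl (5-oxocyclopent-1-en-1-yl)methyl carbonate | O=C1CCC=C1COC(=O)OC(C)(C)C | intermediate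
3 | 3-methylfuran-2(5H)-one | CC1=CCOC1=O | starting material
4 | (5S)-3-methyl-5-[(1R)-2-methylidene-3-oxocyclopentyl]furan-2(5H)-one | C=C1C(=O)CC[C@H]1[C@H]1OC(=O)C(C)=C1 | intermediate
5 | (5S)-5-[(1R,3S)-3-hydroxy-2-methylidenecyclopentyl]-3-methylfuran-2(5H)-one (major carbinol epimer) | C=C1[C@@H](O)CC[C@H]1[C@H]1OC(=O)C(C)=C1 | intermediate
6 | 3-bromobut-3-en-1-ol | OCCC(Br)=C | starting material
7 | 2,4-dibromobut-1-ene | BrCCC(Br)=C | intermediate
8 | (3-bromobut-3-en-1-yl)magnesium bromide | Br[Mg]CCC(Br)=C | intermediate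
9 | [(2R,3S)-3-(3-bromobut-3-en-1-yl)-4-methyl-2-[(1R,3S)-2-methylidene-3-(trimethylsilyloxy)cyclopentyl]-2,3-dihydrofuran-5-yl]oxy-trimethylsilane | C=C1[C@@H](O[Si](C)(C)C)CC[C@H]1[C@H]1OC(O[Si](C)(C)C)=C(C)[C@@H]1CCC(Br)=C | intermediate
10 | (3R,4S,5S)-4-(3-bromobut-3-en-1-yl)-5-[(1R,3S)-3-hydroxy-2-methylidenecyclopentyl]-3-methyloxolan-2-one | C=C1[C@@H](O)CC[C@H]1[C@H]1OC(=O)[C@H](C)[C@@H]1CCC(Br)=C | intermediate
11 | (3S,4S,5S)-4-(3-bromobut-3-en-1-yl)-5-[(1R,3S)-3-hydroxy-2-methylidenecyclopentyl]-3-methyloxolan-2-one | C=C1[C@@H](O)CC[C@H]1[C@H]1OC(=O)[C@@H](C)[C@@H]1CCC(Br)=C | intermediate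
12 | (3R,4S,5S)-4-(3-bromobut-3-en-1-yl)-3-methyl-5-[(1R)-2-methylidene-3-oxocyclopentyl]oxolan-2-one | C=C1C(=O)CC[C@H]1[C@H]1OC(=O)[C@H](C)[C@@H]1CCC(Br)=C | intermediate
13 | (3R,4S,5S)-4-(3-bromobut-3-en-1-yl)-3-methyl-5-[(1R)-5-methylidene-4-oxocyclopent-2-en-1-yl]oxolan-2-one | C=C1C(=O)C=C[C@H]1[C@H]1OC(=O)[C@H](C)[C@@H]1CCC(Br)=C | intermediate
14 | (3R,3aS,6aR,9aR,9bS)-3-methyl-6,9-dimethylidene-octahydroazuleno[4,5-b]furan-2,8-dione; (11R)-3-oxoguaia-4(15),10(14)-dien-12,6α-olide | C=C1C(=O)C[C@H]2C(=C)CC[C@@H]3[C@H](OC(=O)[C@@H]3C)[C@H]21 | intermediate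
15 | (3S,4S,5S)-4-(3-bromobut-3-en-1-yl)-3-methyl-5-[(1R)-2-methylidene-3-oxocyclopentyl]oxolan-2-one | C=C1C(=O)CC[C@H]1[C@H]1OC(=O)[C@@H](C)[C@@H]1CCC(Br)=C | intermediate
16 | (3S,4S,5S)-4-(3-bromobut-3-en-1-yl)-3-methyl-5-[(1R)-5-methylidene-4-oxocyclopent-2-en-1-yl]oxolan-2-one | C=C1C(=O)C=C[C@H]1[C@H]1OC(=O)[C@@H](C)[C@@H]1CCC(Br)=C | intermediate
17 | (5R,6S,7S,11S)-3-oxoguaia-1,4(15),10(14)-trien-12,6α-olide (5α-H, 6β-H, 7α-H, 11β-H) | C=C1C(=O)C=C2C(=C)CC[C@@H]3[C@H](OC(=O)[C@H]3C)[C@@H]12 | intermediate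
18 | Diels–Alder adduct, the 1(10)-ene isomer of 19 with sp3 C-2 (2S, H-2 β); other centres as in 19 | C=C1C(=O)[C@H]2C3=C(CC[C@@H]4[C@H](OC(=O)[C@H]4C)[C@@H]13)CC[C@]21C(=O)C[C@H]2C(=C)CC[C@@H]3[C@H](OC(=O)[C@@H]3C)[C@H]21 | intermediate
19 | CNP0240988.1: spiro dimer in which C-2/C-1/C-10/C-14 of a 3-oxoguaia-1,4(15)-dien-12,6α-olide and C-4'/C-15' of a 3'-oxoguai-10'(14')-en-12',6'α-olide form a cyclohexene (5R,6S,7S,10S,11S,1'R,4'R,5'R,6'S,7'S,11'R) | C=C1C(=O)C2=C3[C@@H](CC[C@@H]4[C@H](OC(=O)[C@H]4C)[C@@H]13)CC[C@]21C(=O)C[C@H]2C(=C)CC[C@@H]3[C@H](OC(=O)[C@@H]3C)[C@H]21 | target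

**Totals**
Total step count: 10. Longest linear sequence: 7 steps (1, 2, 3, 5, 6, 9, 10; the branch through 7 and 8 is equally long).

**Three steps most likely to fail**

Step 2 (the proposed new reaction). The dienolate may attack the exocyclic CH2 instead of the ring carbon, react at its α-carbon, alkylate twice at the now tertiary γ-position, or give poor dr; the sense of induction of the catalyst also has to be confirmed. The fallback uses known reactions only, sets out from 3 and comes back at 13 and 16. Silylation of 3 (TMSOTf, Et3N) gives trimethyl[(3-methylfuran-2-yl)oxy]silane F1. An imidazolidinone-catalysed Mukaiyama–Michael addition of F1 to (E)-penta-2,4-dienal ((2S,5S)-5-benzyl-2-tert-butyl-3-methylimidazolidin-4-one·2,4-dinitrobenzoic acid, CH2Cl2/H2O, −70 °C) sets C-5 and C-6 and gives (3S)-3-[(2R)-4-methyl-5-oxo-2,5-dihydrofuran-2-yl]pent-4-enal F2. Organocatalytic α-methylenation (aqueous CH2O, pyrrolidine/propionic acid, i-PrOH, 45 °C) gives (3R)-2-methylidene-3-[(2S)-4-methyl-5-oxo-2,5-dihydrofuran-2-yl]pent-4-enal F3. Vinylmagnesium bromide (THF, −78 °C) adds 1,2 to give (5S)-5-[(3R)-5-hydroxy-4-methylidenehepta-1,6-dien-3-yl]-3-methylfuran-2(5H)-one F4 (carbinol epimers, erased later). Ring-closing metathesis (second-generation Grubbs catalyst RuCl2(=CHPh)(PCy3)(SIMes), CH2Cl2, 40 °C) forms the C-1/C-2 alkene and gives (5S)-5-[(1R)-4-hydroxy-5-methylidenecyclopent-2-en-1-yl]-3-methylfuran-2(5H)-one F5. Copper-catalysed addition of 8 as in step 5 gives (3R,4S,5S)-4-(3-bromobut-3-en-1-yl)-5-[(1R)-4-hydroxy-5-methylidenecyclopent-2-en-1-yl]-3-methyloxolan-2-one F6, and KOt-Bu as in step 6 converts part of it into the (3S,4S,5S)-epimer F7. MnO2 (CH2Cl2) oxidises F6 to 13 and F7 to 16.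

Step 8. The vinylpalladium may be reduced by formate before the 7-exo insertion, and palladium hydride may isomerise or reduce the exocyclic enone. The fallback sets out from 13 and comes back at 14 by a radical instead of an organopalladium ring closure: tributyltin hydride (slow addition), AIBN, benzene, 80 °C; the vinyl radical cyclises 7-exo-trig onto C-1 and the α-keto radical is reduced. Its only product is 14, so no further compound F0 arises.

Step 10. The one-pot sequence may suffer from self-dimerisation of 17, intermolecular Heck reaction or isomerisation of 14, and from the C-10 epimer if the proton shift is not suprafacial. The fallback separates the events, sets out from 16 and comes back at 18. Reductive Heck cyclisation of 16 under the conditions of step 8 gives (11S)-3-oxoguaia-4(15),10(14)-dien-12,6α-olide F8. TBSOTf, Et3N (CH2Cl2, −78 °C) gives its 3-(tert-butyldimethylsilyloxy)-2,4(15),10(14)-triene F9. Saegusa–Ito oxidation of F9 with Pd(OAc)2 (1.1 equiv, MeCN, 25 °C) in the presence of 14 generates 17, which is trapped as the isolated adduct 18. This is the known dehydrogenation/Diels–Alder dimerisation of closely related guaianolides. TBD then converts 18 into 19, and the two C-10 epimers can be separated at this point if needed.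

**Further compounds**
F1 | step 2 | trimethyl[(3-methylfuran-2-yl)oxy]silane | Cc1ccoc1O[Si](C)(C)C
F2 | step 2 | (3S)-3-[(2R)-4-methyl-5-oxo-2,5-dihydrofuran-2-yl]pent-4-enal | O=CC[C@@H](C=C)[C@H]1OC(=O)C(C)=C1
F3 | step 2 | (3R)-2-methylidene-3-[(2S)-4-methyl-5-oxo-2,5-dihydrofuran-2-yl]pent-4-enal | C=C(C=O)[C@@H](C=C)[C@H]1OC(=O)C(C)=C1
F4 | step 2 | (5S)-5-[(3R)-5-hydroxy-4-methylidenehepta-1,6-dien-3-yl]-3-methylfuran-2(5H)-one | C=CC(O)C(=C)[C@@H](C=C)[C@H]1OC(=O)C(C)=C1
F5 | step 2 | (5S)-5-[(1R)-4-hydroxy-5-methylidenecyclopent-2-en-1-yl]-3-methylfuran-2(5H)-one | C=C1C(O)C=C[C@H]1[C@H]1OC(=O)C(C)=C1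
F6 | step 2 | (3R,4S,5S)-4-(3-bromobut-3-en-1-yl)-5-[(1R)-4-hydroxy-5-methylidenecyclopent-2-en-1-yl]-3-methyloxolan-2-one | C=C1C(O)C=C[C@H]1[C@H]1OC(=O)[C@H](C)[C@@H]1CCC(Br)=C
F7 | step 2 | (3S,4S,5S)-4-(3-bromobut-3-en-1-yl)-5-[(1R)-4-hydroxy-5-methylidenecyclopent-2-en-1-yl]-3-methyloxolan-2-one | C=C1C(O)C=C[C@H]1[C@H]1OC(=O)[C@@H](C)[C@@H]1CCC(Br)=C
F0 | step 8 | none | none
F8 | step 10 | (11S)-3-oxoguaia-4(15),10(14)-dien-12,6α-olide (1α-H, 5α-H, 6β-H, 7α-H, 11β-H) | C=C1C(=O)C[C@H]2C(=C)CC[C@@H]3[C@H](OC(=O)[C@H]3C)[C@H]21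
F9 | step 10 | (11S)-3-(tert-butyldimethylsilyloxy)guaia-2,4(15),10(14)-trien-12,6α-olide (1α-H, 5α-H, 6β-H, 7α-H) | C=C1C(O[Si](C)(C)C(C)(C)C)=C[C@H]2C(=C)CC[C@@H]3[C@H](OC(=O)[C@H]3C)[C@H]21
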